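**Strategy.** The route rests on disconnecting the C3=C4 alkene of the 2H-pyran ring (O1–C2(CH3)2–C3=C4–C4a–C8a) fused to the acylphloroglucinol benzene ring. Ring-closing metathesis joins an aryl vinyl group on the future C4a to the vinyl terminus of a 1,1-dimethylallyl ether on the oxygen para to the isobutyryl ketone. One operation forms the pyran ring and its only C=C bond, with loss of ethene. The precursor is the unprotected 3-vinyl-2,6-dihydroxy-4-(1,1-dimethylallyloxy)isobutyrophenone, assembled from phloroglucinol in five steps. The free C8 position of the chromene is then bridged through a methylene group to a 4-hydroxy-2-pyranone made from pentan-3-one.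

Key step: step 6

Remark: the target has no stereocentre and the cis geometry of the ring alkene follows from ring size; silyl enol ether 12 is drawn as its Z isomer but an isomer mixture serves equally, since the geometry is erased in step 8.

**Step 1**
Reactants: 1 phloroglucinol (benzene-1,3,5-triol); 2 2-methylpropanoyl chloride
Product: 3 2-methyl-1-(2,4,6-trihydroxyphenyl)propan-1-one
Conditions: AlCl3 (4 equiv), PhNO2, 25 → 65 °C; then ice/1 M HCl
Reagents that add atoms: none
Why: Friedel–Crafts C-acylation of the symmetric, strongly activated triol should stop after one acyl group because the aluminium-complexed aryl ketone is deactivated.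

**Step 2**
Reactants: 3 2-methyl-1-(2,4,6-trihydroxyphenyl)propan-1-one; 4 3-chloro-3-methylbut-1-yne
Product: 5 1-[2,6-dihydroxy-4-(2-methylbut-3-yn-2-yloxy)phenyl]-2-methylpropan-1-one
Conditions: 4 (1.05 equiv), DBU (1.3 equiv), CuCl2·2H2O (1 mol%), MeCN, 0 °C
Reagents that add atoms: none
Why: Copper-catalysed propargylic O-alkylation of a phenol with a tertiary propargylic chloride should take place at the 4-hydroxyl, the only one not hydrogen-bonded to the ketone and the most acidic, and at 0 °C the new ether cannot undergo Claisen rearrangement.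

**Step 3**
Reactants: 5 1-[2,6-dihydroxy-4-(2-methylbut-3-yn-2-yloxy)phenyl]-2-methylpropan-1-one
Product: 7 2,4-dihydroxy-6-(2-methylbut-3-yn-2-yloxy)-3-(2-methylpropanoyl)benzaldehyde, via aryl iminium chloride 6 (not isolated)
Conditions: POCl3 (1.2 equiv), DMF (3 equiv), EtOAc, 0 °C → rt; then aq. NaOAc, 0 °C → rt
Reagents that add atoms: N,N-dimethylformamide, CN(C)C=O; water, O
Why: Vilsmeier–Haack formylation should attack one of the two equivalent ring carbons, each activated by three oxygen substituents, and stop there because the iminium group deactivates the ring, while the tertiary α-carbon of the ketone rules out chromone formation and the buffered hydrolysis spares the tertiary propargylic ether.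

**Step 4**
Reactants: 7 2,4-dihydroxy-6-(2-methylbut-3-yn-2-yloxy)-3-(2-methylpropanoyl)benzaldehyde
Product: 8 2,4-dihydroxy-6-(2-methylbut-3-en-2-yloxy)-3-(2-methylpropanoyl)benzaldehyde
Conditions: H2 (1 atm), Pd/CaCO3 poisoned with Pb(OAc)2 (Lindlar catalyst), quinoline, EtOAc, rt, stopped after 1 equiv H2
Reagents that add atoms: none
Why: Lindlar semi-hydrogenation should reduce the terminal alkyne to the vinyl group without touching the carbonyl groups, and it is placed here because no other alkene is yet present to be over-reduced.

**Step 5**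
Reactants: 8 2,4-dihydroxy-6-(2-methylbut-3-en-2-yloxy)-3-(2-methylpropanoyl)benzaldehyde
Product: 9 1-[3-ethenyl-2,6-dihydroxy-4-(2-methylbut-3-en-2-yloxy)phenyl]-2-methylpropan-1-one
Conditions: Ph3PCH3Br (3.5 equiv), KOtBu (3.4 equiv), THF, 0 °C → rt; then aq. NH4Cl
Reagents that add atoms: methyltriphenylphosphonium bromide, C[P+](c1ccccc1)(c1ccccc1)c1ccccc1.[Br-]
Why: Wittig methylenation of a free hydroxybenzaldehyde with excess ylide should work because two equivalents serve as base for the phenols and the remainder olefinates the aldehyde, whereas the ketone, flanked by two phenoxides and an isopropyl group, is too hindered and electron-rich to react.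

**Step 6**
Reactants: 9 1-[3-ethenyl-2,6-dihydroxy-4-(2-methylbut-3-en-2-yloxy)phenyl]-2-methylpropan-1-one
Product: 10 1-(5,7-dihydroxy-2,2-dimethyl-2H-chromen-6-yl)-2-methylpropan-1-one
Conditions: RuCl2(=CHPh)(PCy3)(H2IMes) (second-generation Grubbs catalyst, 5 mol%), degassed CH2Cl2 (0.01 M), 25–40 °C, argon sparge
Reagents that add atoms: none
Why: Ring-closing olefin metathesis by the metallacyclobutane mechanism: the ruthenium benzylidene first exchanges onto the unhindered styrenyl vinyl group of 9, the resulting aryl carbene adds in an intramolecular [2+2] fashion to the neopentyl-type vinyl group of the ether, and cycloreversion releases the chromene and a ruthenium methylidene while ethene leaves the solution. The closest known reaction type is the metathesis closure of 2-vinylaryl allyl and 1,1-dimethylallyl ethers to 2H-chromenes. The pyran ring (O1, C2, C3, C4, C4a, C8a) is closed as a six-membered ring by forming the C3=C4 bond with both alkene carbons inside the ring, so the alkene can only be cis, and no stereocentre is created. The step needs chemoselectivity for metathesis over aromatic Claisen rearrangement of the tertiary allyl aryl ether toward the free ring carbon and over intermolecular cross-metathesis. The first is secured by working at or below 40 °C and by the quaternary carbon, which carries no allylic hydrogen and so excludes alkene migration; the second by high dilution, the ortho arrangement of the two alkenes and the gem-dimethyl effect. The phenols are left free because both are hydrogen-bonded to the ketone and the catalyst tolerates phenols.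

**Step 7**
Reactants: 11 pentan-3-one
Product: 12 (Z)-3-(trimethylsilyloxy)pent-2-ene
Conditions: Me3SiCl (1.2 equiv), Et3N (2.4 equiv), DMF, 80 °C; distillation
Reagents that add atoms: chlorotrimethylsilane, C[Si](C)(C)Cl
Why: Silyl enol ether formation under equilibrating amine conditions should give a single regioisomer because the ketone is symmetric.

**Step 8**
Reactants: 12 (Z)-3-(trimethylsilyloxy)pent-2-ene; 13 malonyl dichloride (propanedioyl dichloride)
Product: 14 6-ethyl-4-hydroxy-5-methyl-2H-pyran-2-one
Conditions: Et2O, −78 °C → rt
Reagents that add atoms: none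
Why: C-acylation of the silyl enol ether by one acyl chloride, followed by lactonisation of the ketone enol oxygen onto the second acyl chloride, is the established 4-hydroxy-2-pyranone synthesis from silyl enol ethers and malonyl dichloride.

**Step 9**
Reactants: 14 6-ethyl-4-hydroxy-5-methyl-2H-pyran-2-one; 10 1-(5,7-dihydroxy-2,2-dimethyl-2H-chromen-6-yl)-2-methylpropan-1-one
Product: 17 3-{[5,7-dihydroxy-2,2-dimethyl-6-(2-methylpropanoyl)-2H-chromen-8-yl]methyl}-6-ethyl-4-hydroxy-5-methyl-2H-pyran-2-one, via pyranone Mannich base 15 (not isolated), via 3-methylidenepyrandione 16 (not isolated)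
Conditions: 14, Eschenmoser's salt (1.0 equiv), MeCN, rt; then 10 (1.1 equiv), 60 °C
Reagents that add atoms: N,N-dimethylmethylideneammonium iodide (Eschenmoser's salt), C=[N+](C)C.[I-]
Why: Mannich aminomethylation of the nucleophilic pyranone C3, thermal loss of dimethylamine to the 3-methylidene-pyran-2,4-dione and Michael-type (Friedel–Crafts) addition of C8 of 10, the only unsubstituted carbon of its phloroglucinol ring, should give the methylene-bridged dimer, a coupling known for acylphloroglucinol–pyranone pairs, and forming the Mannich base before 10 is added keeps the iminium salt away from the chromene.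

**Compound list**
1 | phloroglucinol (benzene-1,3,5-triol) | Oc1cc(O)cc(O)c1 | starting material
2 | 2-methylpropanoyl chloride | CC(C)C(Cl)=O | starting material
3 | 2-methyl-1-(2,4,6-trihydroxyphenyl)propan-1-one | CC(C)C(=O)c1c(O)cc(O)cc1O | intermediate
4 | 3-chloro-3-methylbut-1-yne | CC(C)(Cl)C#C | starting material
5 | 1-[2,6-dihydroxy-4-(2-methylbut-3-yn-2-yloxy)phenyl]-2-methylpropan-1-one | CC(C)C(=O)c1c(O)cc(OC(C)(C)C#C)cc1O | intermediate
6 | N-{[2,4-dihydroxy-6-(2-methylbut-3-yn-2-yloxy)-3-(2-methylpropanoyl)phenyl]methylidene}-N-methylmethanaminium chloride (not isolated) | CC(C)C(=O)c1c(O)cc(OC(C)(C)C#C)c(C=[N+](C)C)c1O.[Cl-] | intermediate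
7 | 2,4-dihydroxy-6-(2-methylbut-3-yn-2-yloxy)-3-(2-methylpropanoyl)benzaldehyde | CC(C)C(=O)c1c(O)cc(OC(C)(C)C#C)c(C=O)c1O | intermediate
8 | 2,4-dihydroxy-6-(2-methylbut-3-en-2-yloxy)-3-(2-methylpropanoyl)benzaldehyde | CC(C)C(=O)c1c(O)cc(OC(C)(C)C=C)c(C=O)c1O | intermediate
9 | 1-[3-ethenyl-2,6-dihydroxy-4-(2-methylbut-3-en-2-yloxy)phenyl]-2-methylpropan-1-one | CC(C)C(=O)c1c(O)cc(OC(C)(C)C=C)c(C=C)c1O | intermediate
10 | 1-(5,7-dihydroxy-2,2-dimethyl-2H-chromen-6-yl)-2-methylpropan-1-one | CC(C)C(=O)c1c(O)cc2OC(C)(C)C=Cc2c1O | intermediate
11 | pentan-3-one | CCC(=O)CC | starting material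
12 | (Z)-3-(trimethylsilyloxy)pent-2-ene | C/C=C(\O[Si](C)(C)C)CC | intermediate
13 | malonyl dichloride (propanedioyl dichloride) | O=C(Cl)CC(=O)Cl | starting material
14 | 6-ethyl-4-hydroxy-5-methyl-2H-pyran-2-one | CCc1oc(=O)cc(O)c1C | intermediate
15 | 3-[(dimethylamino)methyl]-6-ethyl-4-hydroxy-5-methyl-2H-pyran-2-one (not isolated) | CCc1oc(=O)c(CN(C)C)c(O)c1C | intermediate
16 | 6-ethyl-5-methyl-3-methylidene-2H-pyran-2,4(3H)-dione (not isolated) | CCC1=C(C)C(=O)C(=C)C(=O)O1 | intermediate
17 | 3-{[5,7-dihydroxy-2,2-dimethyl-6-(2-methylpropanoyl)-2H-chromen-8-yl]methyl}-6-ethyl-4-hydroxy-5-methyl-2H-pyran-2-one | CCc1oc(=O)c(Cc2c(O)c(C(=O)C(C)C)c(O)c3c2OC(C)(C)C=C3)c(O)c1C | target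

**Step count and risk**
Total step count: 9. Longest linear sequence: 7 steps (steps 1–6, then step 9); the pyranone branch (steps 7–8) joins in step 9.

Steps most likely to fail:

Step 6 (key step). The ruthenium may be held as an unreactive chelated aryl carbene by the ortho ether oxygen, so that closure stalls and, on warming, Claisen rearrangement of the tertiary allyl aryl ether takes over. The fallback closes the pyran ring by a pericyclic cascade instead; it sets out from propargyl ether 5 and comes back to the route at chromene 10. Heating 5 in N,N-diethylaniline or o-xylene at 140–180 °C should bring about propargyl Claisen rearrangement to either of the two equivalent ortho carbons, 1,5-hydrogen shift and oxa-6π electrocyclisation, the classical entry to 2,2-dimethyl-2H-chromenes. No compound outside the list is formed (none F0).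

Step 5. Olefination may stall because the aldehyde, once both phenols are deprotonated, is a doubly vinylogous carboxylate and a poor electrophile. The fallback uses protecting groups; it sets out from aldehyde 8 and comes back at chromene 10. Both phenols of 8 are capped with NaH and chloromethyl methyl ether in DMF at 0 °C to give 2,4-bis(methoxymethoxy)-6-(2-methylbut-3-en-2-yloxy)-3-(2-methylpropanoyl)benzaldehyde F1. Its neutral aldehyde should take up Ph3P=CH2 (1.3 equiv, THF, 0 °C) to give 1-[3-ethenyl-2,6-bis(methoxymethoxy)-4-(2-methylbut-3-en-2-yloxy)phenyl]-2-methylpropan-1-one F2. Ring-closing metathesis under the conditions of step 6 should then give 1-[5,7-bis(methoxymethoxy)-2,2-dimethyl-2H-chromen-6-yl]-2-methylpropan-1-one F3. HCl in methanol at room temperature, which 2,2-dimethylchromenes tolerate, should free both phenols and return 10.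

Step 3. The tertiary propargylic ether may be cleaved under the acidic chloroiminium conditions, or O-formylation of the phenols may compete with ring substitution. The fallback installs the vinyl group by cross-coupling in place of formylation and olefination; it sets out from ether 5 and comes back at precursor 9, replacing steps 3 to 5. N-Iodosuccinimide (1.0 equiv, MeCN, 0 °C) should iodinate one of the two equivalent ring carbons to give 1-[2,6-dihydroxy-3-iodo-4-(2-methylbut-3-yn-2-yloxy)phenyl]-2-methylpropan-1-one F4. Stille coupling with tributyl(vinyl)stannane and Pd(PPh3)4 in toluene at 80 °C should give 1-[3-ethenyl-2,6-dihydroxy-4-(2-methylbut-3-yn-2-yloxy)phenyl]-2-methylpropan-1-one F5. Lindlar semi-hydrogenation as in step 4, stopped at one equivalent of hydrogen, should then give 9.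

**Further compounds**
F0 | step 6 | none | none
F1 | step 5 | 2,4-bis(methoxymethoxy)-6-(2-methylbut-3-en-2-yloxy)-3-(2-methylpropanoyl)benzaldehyde | CC(C)C(=O)c1c(OCOC)cc(OC(C)(C)C=C)c(C=O)c1OCOC
F2 | step 5 | 1-[3-ethenyl-2,6-bis(methoxymethoxy)-4-(2-methylbut-3-en-2-yloxy)phenyl]-2-methylpropan-1-one | CC(C)C(=O)c1c(OCOC)cc(OC(C)(C)C=C)c(C=C)c1OCOC
F3 | step 5 | 1-[5,7-bis(methoxymethoxy)-2,2-dimethyl-2H-chromen-6-yl]-2-methylpropan-1-one | CC(C)C(=O)c1c(OCOC)cc2OC(C)(C)C=Cc2c1OCOC
F4 | step 3 | 1-[2,6-dihydroxy-3-iodo-4-(2-methylbut-3-yn-2-yloxy)phenyl]-2-methylpropan-1-one | CC(C)C(=O)c1c(O)cc(OC(C)(C)C#C)c(I)c1O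
F5 | step 3 | 1-[3-ethenyl-2,6-dihydroxy-4-(2-methylbut-3-yn-2-yloxy)phenyl]-2-methylpropan-1-one | CC(C)C(=O)c1c(O)cc(OC(C)(C)C#C)c(C=C)c1O
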